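**Strategy.** Everything rests on breaking C8–C10 and the C7–ring A bond (C7: aryl-bearing CH of the seven-membered ring; C8: CH common to both carbocycles; C10/C9: indane CH carrying 4-hydroxyphenyl/3,5-dihydroxyphenyl; ring A: resorcinol at C7; ring B: resorcinol fused to both rings). A single acid treatment of an (E)-stilbene keto carbinol forms both rings and three stereocentres: the 4-methoxyphenyl group on C10 supports a benzylic cation, the stilbene carbon C8 sits in 1,5-relation to it across ring B, and the resulting C7 cation meets the ring-A position next to the carbonyl, ortho and para to the two methoxy groups. The precursor has C9 as its only stereocentre that lasts and an electron-poor bis-mesylate aryl on C9.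

Key step: step 8

Remark 1 (protecting groups): the aryl on C9 ends up cis to C7 on the indane. As a free or methylated resorcinol it would be the better partner for the C7 cation, closing a six-membered bridged ring. It is therefore carried as its bis(methanesulfonate) until after the key step; all other phenols are methyl ethers.

Remark 2 (assumption on C10): C10 is destroyed in step 8, so either C10 epimer serves as long as it has (S)-C9. The reduction in step 7 is assumed to follow the Felkin sense, which pairs the (S,S) catalyst with the (9S,10S) carbinol. If the sense were the opposite, the (R,R) catalyst would give the (9S,10R) carbinol and the same cation.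

Step 1
Reactants: 1 3,5-dimethoxybenzaldehyde
Product: 2 2,6-dibromo-3,5-dimethoxybenzaldehyde
Conditions: Br2 (2.2 equiv), AcOH, rt
Reagents that add atoms: bromine, BrBr
Why: Electrophilic aromatic bromination; each position ortho to the formyl group is ortho to one methoxy group and para to the other, so both react before the more hindered C4 between the two methoxy groups.

Step 2
Reactants: 2 2,6-dibromo-3,5-dimethoxybenzaldehyde; 3 diethyl (4-methoxybenzyl)phosphonate
Product: 4 2,4-dibromo-1,5-dimethoxy-3-[(E)-2-(4-methoxyphenyl)ethenyl]benzene
Conditions: KOt-Bu, THF, 0 °C → rt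
Reagents that add atoms: none
Why: Horner–Wadsworth–Emmons olefination of a non-enolisable aldehyde with a benzylic phosphonate anion, which should give the (E)-stilbene and leave both C–Br bonds untouched.

Step 3
Reactants: 4 2,4-dibromo-1,5-dimethoxy-3-[(E)-2-(4-methoxyphenyl)ethenyl]benzene; 5 3,5-dimethoxybenzoyl chloride
Product: 7 [3-bromo-4,6-dimethoxy-2-[(E)-2-(4-methoxyphenyl)ethenyl]phenyl](3,5-dimethoxyphenyl)methanone, via aryllithium 6 (not isolated)
Conditions: n-BuLi (1.0 equiv), THF, −78 °C; then cannulation into 5 (1.3 equiv), THF, −78 °C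
Reagents that add atoms: none
Why: Bromine–lithium exchange on one of two equivalent bromides (faster than addition of n-BuLi to the stilbene at −78 °C), then acylation of the aryllithium by inverse addition to the aroyl chloride; the 2,6-disubstituted diaryl ketone is too hindered for a second addition.

Step 4
Reactants: 8 5-bromobenzene-1,3-diol
Product: 9 5-bromo-1,3-phenylene dimethanesulfonate
Conditions: MsCl (2.4 equiv), Et3N, CH2Cl2, 0 °C
Reagents that add atoms: methanesulfonyl chloride, CS(=O)(=O)Cl
Why: O-Sulfonylation of both phenols; the mesylates make this ring electron-poor and should be inert to the palladium catalysts used below, to transfer hydrogenation and to acid.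

Step 5
Reactants: 9 5-bromo-1,3-phenylene dimethanesulfonate; 10 1-(4-methoxyphenyl)ethan-1-one (2 equiv)
Product: 11 5-[2-(4-methoxyphenyl)-2-oxoethyl]-1,3-phenylene dimethanesulfonate
Conditions: Pd2(dba)3 (1 mol%), Xantphos (2.4 mol%), K3PO4, toluene, 80 °C
Reagents that add atoms: none
Why: Palladium-catalysed α-arylation of a methyl ketone enolate at the C–Br bond; the chelating ligand and excess ketone favour monoarylation, and the phosphate base spares the mesylates.

Step 6
Reactants: 7 [3-bromo-4,6-dimethoxy-2-[(E)-2-(4-methoxyphenyl)ethenyl]phenyl](3,5-dimethoxyphenyl)methanone; 11 5-[2-(4-methoxyphenyl)-2-oxoethyl]-1,3-phenylene dimethanesulfonate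
Product: 12 racemic 5-[1-[3-(3,5-dimethoxybenzoyl)-4,6-dimethoxy-2-[(E)-2-(4-methoxyphenyl)ethenyl]phenyl]-2-(4-methoxyphenyl)-2-oxoethyl]-1,3-phenylene dimethanesulfonate
Conditions: Pd2(dba)3 (2.5 mol%), P(t-Bu)3·HBF4 (6 mol%), K3PO4, toluene, 100 °C
Reagents that add atoms: none
Why: Palladium-catalysed ketone α-arylation of the readily formed deoxybenzoin enolate with a di-ortho-substituted aryl bromide, for which a bulky monophosphine promotes oxidative addition and reductive elimination; the product rests as its hindered enolate, so it is not arylated again, and C9 is formed racemic.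

Step 7
Reactants: 12 racemic diketone
Product: 13 5-[(1S,2S)-1-[3-(3,5-dimethoxybenzoyl)-4,6-dimethoxy-2-[(E)-2-(4-methoxyphenyl)ethenyl]phenyl]-2-hydroxy-2-(4-methoxyphenyl)ethyl]-1,3-phenylene dimethanesulfonate (C9 S, C10 S)
Conditions: RuCl[(S,S)-TsDPEN](p-cymene) (2 mol%), HCO2H/Et3N (1:1), DMF, 40 °C; chromatographic removal of the minor diastereomer
Reagents that add atoms: none
Why: Noyori–Ikariya asymmetric transfer hydrogenation with dynamic kinetic resolution: the doubly benzylic C9–H next to the ketone epimerises under the amine, the (S,S) catalyst delivers hydride to the aryl ketone to give (S)-C10, and the C9 epimer that holds the bulky ring-B group anti to the incoming hydride (Felkin–Anh sense) should react faster and so fix (S)-C9, while the twisted 2,6-disubstituted diaryl ketone is expected to react far more slowly.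

Step 8
Reactants: 13 (9S,10S)-stilbene keto carbinol
Product: 16 (7S,8R,9S,10S)-hexamethyl ether bis(methanesulfonate) of 18, via C10 benzylic cation 14 (not isolated), via indanyl C7 cation 15 (not isolated)
Conditions: TfOH (0.1 equiv), HFIP/CH2Cl2 (1:4), −40 °C → rt
Reagents that add atoms: none
Why: Acid ionises the C10 carbinol to the 4-methoxybenzylic cation 14, the stilbene adds through C8 to close the indane and hand the charge to C7 (cation 15, again stabilised by a 4-methoxyphenyl group), and 15 alkylates ring A at the carbon next to the carbonyl, which lies ortho to one methoxy group and para to the other. The nearest precedents are the Brønsted-acid cyclisations in which a benzylic cation of a resveratrol dimer is taken up by its neighbouring stilbene to give an indane, followed by arene capture of the new cation, and Friedel–Crafts alkylations that form benzo-fused cycloheptanes. The five-membered ring closes 5-exo-trig with respect to the C8=C7 bond, and the seven-membered ring closes by intramolecular Friedel–Crafts alkylation, exo with respect to the quinoid C7=aryl bond of 15. C10 is set by C9, because the cation is attacked on the face that leaves its anisyl group trans to the C9 aryl; C8 places its cationic branch trans to the C10 anisyl group, helped by the (E) geometry and by reversible loss and return of H8; C7 is set in the arylation through the rotamer that turns its anisyl group away from C10, which leaves H7 and H8 trans. The step needs capture of 15 by ring A and not by the C9 aryl, which stands cis to C7 and could close a six-membered bridged ring: the two mesylates make that aryl inert, and they also disfavour hydride or aryl shift towards C9. It further needs ring closure to outrun loss of H9 from 14, which the ortho-placed styrene (five-membered transition state), catalytic acid and low temperature are meant to secure.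

Step 9
Reactants: 16 (7S,8R,9S,10S)-hexamethyl ether bis(methanesulfonate) of 18
Product: 17 (7S,8R,9S,10S)-hexamethyl ether of 18 with free 3,5-dihydroxyphenyl on C9
Conditions: KOH, MeOH/THF/H2O, 60 °C; aq. NH4Cl
Reagents that add atoms: none
Why: Sulfonate ester hydrolysis by attack of hydroxide at sulfur frees the two phenols; the methyl ethers, the non-enolisable diaryl ketone and the four stereocentres (none α to a carbonyl) should be unaffected.

Step 10
Reactants: 17 (7S,8R,9S,10S)-hexamethyl ether of 18
Product: 18 target CNP0116600.1, (7S,8R,9S,10S)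
Conditions: BBr3 (12 equiv), CH2Cl2, −78 °C → rt; MeOH, H2O
Reagents that add atoms: none
Why: Boron tribromide demethylation: bromide attacks the methyl group of each boron-complexed aryl ether and hydrolysis of the aryl borates on work-up frees the six phenols without touching the carbon skeleton or the stereocentres.

**Compound list**

1 | 3,5-dimethoxybenzaldehyde | COc1cc(C=O)cc(OC)c1 | starting material
2 | 2,6-dibromo-3,5-dimethoxybenzaldehyde | COc1cc(OC)c(Br)c(C=O)c1Br | intermediate
3 | diethyl (4-methoxybenzyl)phosphonate | CCOP(=O)(Cc1ccc(OC)cc1)OCC | starting material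
4 | 2,4-dibromo-1,5-dimethoxy-3-[(E)-2-(4-methoxyphenyl)ethenyl]benzene | COc1ccc(/C=C/c2c(Br)c(OC)cc(OC)c2Br)cc1 | intermediate
5 | 3,5-dimethoxybenzoyl chloride | COc1cc(cc(OC)c1)C(Cl)=O | starting material
6 | [3-bromo-4,6-dimethoxy-2-[(E)-2-(4-methoxyphenyl)ethenyl]phenyl]lithium | COc1ccc(/C=C/c2c([Li])c(OC)cc(OC)c2Br)cc1 | intermediate (not isolated)
7 | [3-bromo-4,6-dimethoxy-2-[(E)-2-(4-methoxyphenyl)ethenyl]phenyl](3,5-dimethoxyphenyl)methanone | COc1cc(OC)cc(c1)C(=O)c1c(OC)cc(OC)c(Br)c1/C=C/c1ccc(OC)cc1 | intermediate
8 | 5-bromobenzene-1,3-diol | Oc1cc(O)cc(Br)c1 | starting material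
9 | 5-bromo-1,3-phenylene dimethanesulfonate | CS(=O)(=O)Oc1cc(Br)cc(OS(C)(=O)=O)c1 | intermediate
10 | 1-(4-methoxyphenyl)ethan-1-one | COc1ccc(cc1)C(C)=O | starting material
11 | 5-[2-(4-methoxyphenyl)-2-oxoethyl]-1,3-phenylene dimethanesulfonate | COc1ccc(cc1)C(=O)Cc1cc(OS(C)(=O)=O)cc(OS(C)(=O)=O)c1 | intermediate
12 | racemic diketone: ring B carries the 3,5-dimethoxybenzoyl group, the (E)-4-methoxystyryl group and C9H[3,5-bis(mesyloxy)phenyl]–C(=O)(4-methoxyphenyl) | COc1cc(OC)cc(c1)C(=O)c1c(OC)cc(OC)c(C(c2cc(OS(C)(=O)=O)cc(OS(C)(=O)=O)c2)C(=O)c2ccc(OC)cc2)c1/C=C/c1ccc(OC)cc1 | intermediate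
13 | (9S,10S)-(E)-stilbene keto carbinol, key-step precursor | COc1cc(OC)cc(c1)C(=O)c1c(OC)cc(OC)c([C@H](c2cc(OS(C)(=O)=O)cc(OS(C)(=O)=O)c2)[C@H](O)c2ccc(OC)cc2)c1/C=C/c1ccc(OC)cc1 | intermediate
14 | C10 4-methoxybenzylic cation with (S)-C9 | COc1cc(OC)cc(c1)C(=O)c1c(OC)cc(OC)c([C@H](c2cc(OS(C)(=O)=O)cc(OS(C)(=O)=O)c2)[CH+]c2ccc(OC)cc2)c1/C=C/c1ccc(OC)cc1 | intermediate (not isolated)
15 | trans,trans-indanyl cation with the charge on C7 | COc1cc(OC)cc(c1)C(=O)c1c(OC)cc(OC)c2c1[C@@H]([CH+]c1ccc(OC)cc1)[C@H](c1ccc(OC)cc1)[C@H]2c1cc(OS(C)(=O)=O)cc(OS(C)(=O)=O)c1 | intermediate (not isolated)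
16 | (7S,8R,9S,10S)-key-step product: ketone bridging rings A and B in a seven-membered ring with C7 and C8; indane C8–C10–C9 on ring B; six OMe, two OMs on the C9 aryl | O=C1c2cc(OC)cc(OC)c2[C@H](c2ccc(OC)cc2)[C@@H]2c3c1c(OC)cc(OC)c3[C@H](c1cc(OS(C)(=O)=O)cc(OS(C)(=O)=O)c1)[C@H]2c1ccc(OC)cc1 | intermediate
17 | (7S,8R,9S,10S)-hexamethyl ether with free 3,5-dihydroxyphenyl on C9 | O=C1c2cc(OC)cc(OC)c2[C@H](c2ccc(OC)cc2)[C@@H]2c3c1c(OC)cc(OC)c3[C@H](c1cc(O)cc(O)c1)[C@H]2c1ccc(OC)cc1 | intermediate
18 | CNP0116600.1, (7S,8R,9S,10S) | O=C1c2cc(O)cc(O)c2[C@H](c2ccc(O)cc2)[C@@H]2c3c1c(O)cc(O)c3[C@H](c1cc(O)cc(O)c1)[C@H]2c1ccc(O)cc1 | target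

**Totals**

Total step count: 10. Longest linear sequence: 8 steps (1, 2, 3, 6, 7, 8, 9, 10).

**Steps most likely to fail**

First, step 8. Loss of H9 from cation 14, or a hydride shift to C9, may compete with ring closure and erode the enantiomeric purity. The cascade may also stall after the first closure, because cation 15 sheds H8 or is held reversibly by the carbonyl oxygen before the slower alkylation of the acyl-bearing ring A. The fallback separates the two ring closures. Setting out from 13, ionisation in TFA/CH2Cl2 at −30 °C should close the five-membered ring and capture the new cation as the indanyl C7 trifluoroacetate F1. After evaporation, F1 would be re-ionised on its own under stronger Friedel–Crafts conditions (TfOH or Bi(OTf)3 in HFIP, rt to 40 °C), which returns to the route at 16.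

Second, step 7. Hydride transfer to the hindered ketone may be slow, the two C9 epimers may be poorly discriminated, or enolisation may be too slow to keep them in equilibrium; each would leave part of the material with (R)-C9. The fallback uses resolution in place of asymmetric catalysis. Setting out from 12, NaBH4 in THF/MeOH at 0 °C should give the racemic carbinol F2, whose major diastereomer is purified on silica. Its enantiomers would be separated by preparative chromatography on a chiral stationary phase; the (9S,10S) enantiomer is 13, where the route is rejoined.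

Third, step 6. Oxidative addition and reductive elimination at the di-ortho-substituted bromide may be too slow with the bulky secondary enolate, so that hydrodebromination of 7 takes over. The fallback assembles C9 by two arylations with the small partner first. Setting out from 7 and 10, α-arylation of the methyl ketone enolate (Pd2(dba)3, P(t-Bu)3·HBF4, NaOt-Bu, toluene, 80 °C) should give the ring-B benzyl ketone F3. A second α-arylation of F3 with the unhindered, electron-poor bromide 9 (Pd2(dba)3, Xantphos, K3PO4, toluene, 100 °C) returns to the route at 12.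

**Further compounds**

F1 | step 8 | trans,trans-indanyl C7 trifluoroacetate (C7 epimers) | COc1cc(OC)cc(c1)C(=O)c1c(OC)cc(OC)c2c1[C@@H](C(OC(=O)C(F)(F)F)c1ccc(OC)cc1)[C@H](c1ccc(OC)cc1)[C@H]2c1cc(OS(C)(=O)=O)cc(OS(C)(=O)=O)c1
F2 | step 7 | racemic carbinol (racemate of 13 and its C10 epimers, no configuration assigned) | COc1cc(OC)cc(c1)C(=O)c1c(OC)cc(OC)c(C(c2cc(OS(C)(=O)=O)cc(OS(C)(=O)=O)c2)C(O)c2ccc(OC)cc2)c1/C=C/c1ccc(OC)cc1
F3 | step 6 | 2-[3-(3,5-dimethoxybenzoyl)-4,6-dimethoxy-2-[(E)-2-(4-methoxyphenyl)ethenyl]phenyl]-1-(4-methoxyphenyl)ethan-1-one | COc1cc(OC)cc(c1)C(=O)c1c(OC)cc(OC)c(CC(=O)c2ccc(OC)cc2)c1/C=C/c1ccc(OC)cc1
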